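**Retrosynthetic overview**

1. Last C–C bond: trans-selective α-benzylation of the β-(arylmethyl)butyrolactone 33 (ring A half) with benzylic bromide 28 (ring B half, the dihydrobenzofuran), then global desilylation.
2. Lactone 33 comes from 1,4-diol 31 by site-selective oxidative lactonisation. Diol 31 comes from allyl arene 13 in the key step, which makes both lactone C–C bonds flanking the Cα–Cβ bond (CH2O–Cβ and C(=O)–Cα) in one flask: Pt-catalysed enantioselective diboration of the allyl C=C, insertion of one CH2 into each C–B bond, oxidation.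
3. Enabling feature: in the oxolan-2-one ring, C4 (Cβ) and C3 (Cα) are vicinal sp3 carbons that carry the two ends of the C5H2–O1–C2(=O) bridge. Cutting C4–C5 and C3–C2 leaves C4–C3 as the terminal C=C of the allyl group of a eugenol-type arene, and its unequal ends (secondary and primary) later tell the two new CH2OH groups apart.
4. 13 from eugenol (1) and 28 from methyl 5-bromovanillate (14): ortho-bromide, Negishi α-arylation, Evans-auxiliary aldol with aldehyde 9 (anti for the open chain on ring A, syn for ring B), reduction; for 28, acid closure of the dihydrobenzofuran follows.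
5. Order of ring formation: dihydrobenzofuran ring (step 15), then butyrolactone ring (step 20); the benzene rings are bought.

Key step: step 19

Abbreviations: TBS = tert-butyldimethylsilyl; pin = pinacolato; Xc = (S)-4-benzyl-2-oxo-1,3-oxazolidin-3-yl; ArA = 3-[(1S,2S)-1,3-bis(TBSO)-1-(4-TBSO-3-methoxyphenyl)propan-2-yl]-4-(TBSO)-5-methoxyphenyl; ArB = (2S,3R)-3-(TBSOCH2)-2-(4-TBSO-3-methoxyphenyl)-7-methoxy-2,3-dihydro-1-benzofuran-5-yl.

Assumption: for each chiral ligand or catalyst named, the antipode meant is the one whose established sense of induction gives the drawn configuration; 9 and 14 are taken as purchasable.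

**Route**

Step 1
Reactants: 1 eugenol
Product: 2 4-allyl-2-bromo-6-methoxyphenol
Conditions: NBS, i-Pr2NH (cat.), CH2Cl2, 0 °C
Reagents that add atoms: N-bromosuccinimide, O=C1CCC(=O)N1Br
Why: Amine-catalysed electrophilic aromatic bromination with NBS should take the only free position ortho to the phenol OH (para is blocked by the allyl group) faster than the allyl C=C reacts.

Step 2
Reactants: 2 4-allyl-2-bromo-6-methoxyphenol
Product: 3 (4-allyl-2-bromo-6-methoxyphenoxy)(tert-butyl)dimethylsilane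
Conditions: TBSCl, imidazole, DMF, rt
Reagents that add atoms: tert-butyldimethylsilyl chloride, CC(C)(C)[Si](C)(C)Cl
Why: Silyl ether formation masks the phenol for the organozinc, enolate and organolithium steps that follow.

Step 3
Reactants: 3 (4-allyl-2-bromo-6-methoxyphenoxy)(tert-butyl)dimethylsilane
Product: 4 tert-butyl 2-[5-allyl-2-(TBSO)-3-methoxyphenyl]acetate
Conditions: BrZnCH2CO2t-Bu, Pd(dba)2 (cat.), P(t-Bu)3 (cat.), THF, rt
Reagents that add atoms: (2-tert-butoxy-2-oxoethyl)zinc bromide, CC(C)(C)OC(=O)C[Zn]Br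
Why: Pd-catalysed Negishi-type α-arylation of a Reformatsky zinc enolate (oxidative addition, transmetalation, reductive elimination) should replace Br by the acetate unit without touching the allyl group or the silyl ether.

Step 4
Reactants: 4 tert-butyl 2-[5-allyl-2-(TBSO)-3-methoxyphenyl]acetate
Product: 5 2-[5-allyl-2-(TBSO)-3-methoxyphenyl]acetic acid
Conditions: TFA, CH2Cl2, 0 °C to rt
Reagents that add atoms: none
Why: Acidolysis of the tert-butyl ester (loss of isobutene) frees the acid, while the aryl silyl ether and the alkene tolerate TFA.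

Step 5
Reactants: 5 2-[5-allyl-2-(TBSO)-3-methoxyphenyl]acetic acid; 6 (S)-4-benzyl-1,3-oxazolidin-2-one
Product: 8 (S)-3-{[5-allyl-2-(TBSO)-3-methoxyphenyl]acetyl}-4-benzyl-1,3-oxazolidin-2-one, via mixed pivalic anhydride 7 (not isolated)
Conditions: t-BuCOCl, Et3N, THF, −20 °C; then LiCl, 6, rt
Reagents that add atoms: none
Why: N-Acylation of the oxazolidinone through the mixed pivalic anhydride with LiCl activation attaches the Evans auxiliary under mild conditions.

Step 6
Reactants: 8 (S)-3-{[5-allyl-2-(TBSO)-3-methoxyphenyl]acetyl}-4-benzyl-1,3-oxazolidin-2-one; 9 4-(TBSO)-3-methoxybenzaldehyde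
Product: 11 (S)-3-{(2R,3S)-2-[5-allyl-2-(TBSO)-3-methoxyphenyl]-3-hydroxy-3-[4-(TBSO)-3-methoxyphenyl]propanoyl}-4-benzyl-1,3-oxazolidin-2-one, via trimethylsilyl ether 10 (not isolated)
Conditions: MgCl2 (cat.), Et3N, Me3SiCl, EtOAc, rt; then MeOH, TFA (cat.)
Reagents that add atoms: none
Why: Magnesium halide-catalysed direct anti-aldol reaction of an N-acyloxazolidinone (Evans anti-aldol): the chelated Z-enolate is attacked on the face opposite the benzyl group and silylation of the aldolate makes the addition irreversible, which should set C2 as R and C3 as S (anti).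

Step 7
Reactants: 11 anti-aldol adduct
Product: 12 (1S,2S)-2-[5-allyl-2-(TBSO)-3-methoxyphenyl]-1-[4-(TBSO)-3-methoxyphenyl]propane-1,3-diol
Conditions: LiBH4, THF, MeOH (1 equiv), 0 °C
Reagents that add atoms: none
Why: Reductive cleavage of the N-acyloxazolidinone with LiBH4 should give the primary alcohol and return the auxiliary without touching the two stereocentres or the alkene.

Step 8
Reactants: 12 (1S,2S)-diol
Product: 13 ArA–CH2–CH=CH2 (1,3-bis-TBS ether of 12; fragment A)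
Conditions: TBSOTf, 2,6-lutidine, CH2Cl2, −78 to 0 °C
Reagents that add atoms: tert-butyldimethylsilyl triflate, CC(C)(C)[Si](C)(C)OS(=O)(=O)C(F)(F)F
Why: Silylation with the silyl triflate protects the secondary benzylic and the primary alcohol, so that only ethers and one terminal alkene remain.

Step 9
Reactants: 14 methyl 3-bromo-4-hydroxy-5-methoxybenzoate
Product: 15 methyl 3-bromo-4-(TBSO)-5-methoxybenzoate
Conditions: TBSCl, imidazole, DMF, rt
Reagents that add atoms: tert-butyldimethylsilyl chloride, CC(C)(C)[Si](C)(C)Cl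
Why: Silyl ether formation masks the phenol for the zinc enolate and boron enolate chemistry.

Step 10
Reactants: 15 methyl 3-bromo-4-(TBSO)-5-methoxybenzoate
Product: 16 methyl 3-(2-tert-butoxy-2-oxoethyl)-4-(TBSO)-5-methoxybenzoate
Conditions: BrZnCH2CO2t-Bu, Pd(dba)2 (cat.), P(t-Bu)3 (cat.), THF, rt
Reagents that add atoms: (2-tert-butoxy-2-oxoethyl)zinc bromide, CC(C)(C)OC(=O)C[Zn]Br
Why: Negishi-type α-arylation of the Reformatsky reagent, to which the aryl methyl ester is inert, installs the arylacetic unit at the position ortho to the protected phenol.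

Step 11
Reactants: 16 methyl 3-(2-tert-butoxy-2-oxoethyl)-4-(TBSO)-5-methoxybenzoate
Product: 17 [2-(TBSO)-3-methoxy-5-(methoxycarbonyl)phenyl]acetic acid
Conditions: TFA, CH2Cl2, 0 °C to rt
Reagents that add atoms: none
Why: Acidolysis cleaves only the tert-butyl ester (loss of isobutene); the methyl ester and the aryl silyl ether should stay.

Step 12
Reactants: 17 [2-(TBSO)-3-methoxy-5-(methoxycarbonyl)phenyl]acetic acid; 6 (S)-4-benzyl-1,3-oxazolidin-2-one
Product: 19 methyl 3-[2-oxo-2-(Xc)ethyl]-4-(TBSO)-5-methoxybenzoate, via mixed pivalic anhydride 18 (not isolated)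
Conditions: t-BuCOCl, Et3N, THF, −20 °C; then LiCl, 6, rt
Reagents that add atoms: none
Why: Mixed-anhydride N-acylation of the oxazolidinone attaches the same Evans auxiliary as in step 5.

Step 13
Reactants: 19 methyl 3-[2-oxo-2-(Xc)ethyl]-4-(TBSO)-5-methoxybenzoate; 9 4-(TBSO)-3-methoxybenzaldehyde
Product: 22 methyl 3-{(2S,3S)-3-hydroxy-1-oxo-1-(Xc)-3-[4-(TBSO)-3-methoxyphenyl]propan-2-yl}-4-(TBSO)-5-methoxybenzoate, via Z-dibutylboron enolate 20 (not isolated), via dibutylboron aldolate 21 (not isolated)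
Conditions: Bu2BOTf, i-Pr2NEt, CH2Cl2, −78 to 0 °C; 9, −78 to 0 °C; then pH 7 buffer, MeOH, H2O2, 0 °C
Reagents that add atoms: none
Why: Evans syn-aldol reaction through the Z-dibutylboron enolate and a closed Zimmerman–Traxler chair, in which the aldehyde meets the enolate face opposite the benzyl group, should set C2 as S (the centre that becomes C3 of the dihydrobenzofuran) and C3 as S.

Step 14
Reactants: 22 syn-aldol adduct
Product: 23 methyl 3-{(1S,2R)-1,3-dihydroxy-1-[4-(TBSO)-3-methoxyphenyl]propan-2-yl}-4-(TBSO)-5-methoxybenzoate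
Conditions: LiBH4, THF, MeOH (1 equiv), 0 °C
Reagents that add atoms: none
Why: LiBH4 reduces the imide much faster than the electron-rich aryl methyl ester, so the auxiliary should be cleaved reductively to the primary alcohol with the ester kept for later.

Step 15
Reactants: 23 diol bis(aryl silyl ether)
Product: 25 methyl (2S,3R)-2-(4-hydroxy-3-methoxyphenyl)-3-(hydroxymethyl)-7-methoxy-2,3-dihydro-1-benzofuran-5-carboxylate, via bis-phenol diol 24 (not isolated)
Conditions: Bu4NF, THF, 0 °C; then TsOH·H2O (excess), rt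
Reagents that add atoms: none
Why: Fluoride desilylation followed by acid-catalysed cyclodehydration: the p-hydroxybenzylic alcohol ionises to a quinone-methide-type cation that the neighbouring phenol oxygen traps in a 5-exo closure, and the adjacent stereocentre (substrate control) should direct the aryl group trans, so the carbinol configuration from step 13 does not matter.

Step 16
Reactants: 25 dihydrobenzofuran phenol alcohol
Product: 26 methyl (2S,3R)-3-(TBSOCH2)-2-[4-(TBSO)-3-methoxyphenyl]-7-methoxy-2,3-dihydro-1-benzofuran-5-carboxylate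
Conditions: TBSCl, imidazole, DMF, rt
Reagents that add atoms: tert-butyldimethylsilyl chloride, CC(C)(C)[Si](C)(C)Cl
Why: Silylation of the phenol and the primary alcohol gives the same fluoride-labile protection as in fragment A.

Step 17
Reactants: 26 bis-TBS ester
Product: 27 ArB–CH2OH
Conditions: i-Bu2AlH, CH2Cl2, −78 °C
Reagents that add atoms: none
Why: Hydride reduction of the aryl ester to the benzylic alcohol should leave the silyl ethers and the cyclic benzylic ether untouched.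

Step 18
Reactants: 27 ArB–CH2OH
Product: 28 ArB–CH2Br (fragment B)
Conditions: CBr4, PPh3, CH2Cl2, 0 °C
Reagents that add atoms: carbon tetrabromide, BrC(Br)(Br)Br
Why: Appel bromination (SN2 at the primary benzylic carbon through the alkoxyphosphonium salt) gives the electrophile under neutral conditions that spare the silyl ethers.

Step 19
Reactants: 13 ArA–CH2–CH=CH2
Product: 31 (2R)-2-(ArA-methyl)butane-1,4-diol, via 1,2-bis(boronate) 29 (not isolated), via 1,4-bis(boronate) 30 (not isolated)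
Conditions: Pt(dba)3 (cat.), (S,S)-TADDOL-derived phenylphosphonite (cat.), B2pin2, THF, 60 °C; then BrCH2Cl, n-BuLi, −78 °C to rt; then NaBO3·4H2O, THF–H2O, rt
Reagents that add atoms: bromochloromethane, ClCBr; sodium perborate, [Na+].[O-]OB=O
Why: Oxidative addition of B2pin2 to the zerovalent platinum–phosphonite complex and syn insertion of the terminal alkene give the vicinal bis(boronate) 29; chloromethyllithium, made in situ by Br/Li exchange, then forms an ate complex at each boron, and the 1,2-metallate shift (Matteson homologation) expels chloride and inserts one CH2 into the secondary C–B bond (new CH2–Cβ bond) and one into the primary C–B bond (new bond from Cα to the later carbonyl carbon), after which perborate turns both C–B bonds into C–OH with retention. The closest known reaction type is the one-flask alkene diboration, double chloromethyllithium homologation and oxidation that leads to 2-substituted butane-1,4-diols. No ring is closed in this step; the lactone ring is closed in step 20. The one new stereocentre (Cβ) is set by catalyst control in the diboration, where the TADDOL-phosphonite ligand selects the alkene face independently of the remote centres of 13, and it is kept because the migrating carbon retains its configuration in the 1,2-shift. The step needs chemoselectivity, namely exactly one insertion per boron: forming the carbenoid at −78 °C in the presence of the boronate favours ate-complex formation over carbenoid decay, a limited excess curbs a second insertion, and 13 offers a single monosubstituted alkene beside ethers that are inert to the reagents.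

Step 20
Reactants: 31 (2R)-2-(ArA-methyl)butane-1,4-diol
Product: 33 (4R)-4-(ArA-methyl)oxolan-2-one, via lactol 32 (not isolated)
Conditions: TEMPO (cat.), PhI(OAc)2, CH2Cl2, rt
Reagents that add atoms: none
Why: TEMPO/PhI(OAc)2 oxidative lactonisation: the oxoammonium salt should oxidise the less hindered, unbranched primary alcohol first, the aldehyde closes to lactol 32 with the β-branched alcohol, and a second oxidation gives the lactone whose carbonyl is the carbon introduced at the primary boron.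

Step 21
Reactants: 33 (4R)-4-(ArA-methyl)oxolan-2-one; 28 ArB–CH2Br
Product: 35 (3R,4R)-4-(ArA-methyl)-3-(ArB-methyl)oxolan-2-one, via lithium enolate 34 (not isolated)
Conditions: LiN(SiMe3)2, THF, −78 °C; then 28, DMPU, −78 to −40 °C
Reagents that add atoms: none
Why: Alkylation of the lithium lactone enolate (SN2) with the benzylic bromide should occur on the face anti to the β-substituent, which unites the two fragments and sets the α-centre as R (3,4-trans, substrate control).

Step 22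
Reactants: 35 hexakis-TBS ether
Product: 36 CNP0199264.2, (3R,4R)-4-{[4-hydroxy-3-[(1S,2S)-1,3-dihydroxy-1-(4-hydroxy-3-methoxyphenyl)propan-2-yl]-5-methoxyphenyl]methyl}-3-{[(2S,3R)-2-(4-hydroxy-3-methoxyphenyl)-3-(hydroxymethyl)-7-methoxy-2,3-dihydro-1-benzofuran-5-yl]methyl}oxolan-2-one
Conditions: Bu4NF, AcOH, THF, 0 °C to rt
Reagents that add atoms: none
Why: Buffered fluoride cleavage of all six silyl ethers (driven by Si–F bond formation) should release the phenols and alcohols without acid that could close the open diol chain onto its phenol and without base strong enough to open the lactone.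

**Compound list**

1 | eugenol (4-allyl-2-methoxyphenol) | C=CCc1ccc(O)c(OC)c1 | starting material
2 | 4-allyl-2-bromo-6-methoxyphenol | C=CCc1cc(Br)c(O)c(OC)c1 | intermediate
3 | (4-allyl-2-bromo-6-methoxyphenoxy)(tert-butyl)dimethylsilane | C=CCc1cc(Br)c(O[Si](C)(C)C(C)(C)C)c(OC)c1 | intermediate
4 | tert-butyl 2-[5-allyl-2-(TBSO)-3-methoxyphenyl]acetate | C=CCc1cc(CC(=O)OC(C)(C)C)c(O[Si](C)(C)C(C)(C)C)c(OC)c1 | intermediate
5 | 2-[5-allyl-2-(TBSO)-3-methoxyphenyl]acetic acid | C=CCc1cc(CC(=O)O)c(O[Si](C)(C)C(C)(C)C)c(OC)c1 | intermediate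
6 | (S)-4-benzyl-1,3-oxazolidin-2-one | O=C1OC[C@H](Cc2ccccc2)N1 | starting material
7 | mixed anhydride of 5 and pivalic acid | C=CCc1cc(CC(=O)OC(=O)C(C)(C)C)c(O[Si](C)(C)C(C)(C)C)c(OC)c1 | intermediate
8 | (S)-3-{[5-allyl-2-(TBSO)-3-methoxyphenyl]acetyl}-4-benzyl-1,3-oxazolidin-2-one | C=CCc1cc(CC(=O)N2[C@@H](Cc3ccccc3)COC2=O)c(O[Si](C)(C)C(C)(C)C)c(OC)c1 | intermediate
9 | 4-(TBSO)-3-methoxybenzaldehyde | COc1cc(C=O)ccc1O[Si](C)(C)C(C)(C)C | starting material
10 | O-trimethylsilyl ether of 11 | COc1cc([C@@H](O[Si](C)(C)C)[C@H](C(=O)N3[C@@H](Cc4ccccc4)COC3=O)c2cc(CC=C)cc(OC)c2O[Si](C)(C)C(C)(C)C)ccc1O[Si](C)(C)C(C)(C)C | intermediate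
11 | (S)-3-{(2R,3S)-2-[5-allyl-2-(TBSO)-3-methoxyphenyl]-3-hydroxy-3-[4-(TBSO)-3-methoxyphenyl]propanoyl}-4-benzyl-1,3-oxazolidin-2-one | COc1cc([C@@H](O)[C@H](C(=O)N3[C@@H](Cc4ccccc4)COC3=O)c2cc(CC=C)cc(OC)c2O[Si](C)(C)C(C)(C)C)ccc1O[Si](C)(C)C(C)(C)C | intermediate
12 | (1S,2S)-2-[5-allyl-2-(TBSO)-3-methoxyphenyl]-1-[4-(TBSO)-3-methoxyphenyl]propane-1,3-diol | COc1cc([C@@H](O)[C@H](CO)c2cc(CC=C)cc(OC)c2O[Si](C)(C)C(C)(C)C)ccc1O[Si](C)(C)C(C)(C)C | intermediate
13 | ArA–CH2–CH=CH2, 1,3-bis-TBS ether of 12 (fragment A) | COc1cc([C@@H](O[Si](C)(C)C(C)(C)C)[C@H](CO[Si](C)(C)C(C)(C)C)c2cc(CC=C)cc(OC)c2O[Si](C)(C)C(C)(C)C)ccc1O[Si](C)(C)C(C)(C)C | intermediate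
14 | methyl 3-bromo-4-hydroxy-5-methoxybenzoate | COC(=O)c1cc(Br)c(O)c(OC)c1 | starting material
15 | methyl 3-bromo-4-(TBSO)-5-methoxybenzoate | COC(=O)c1cc(Br)c(O[Si](C)(C)C(C)(C)C)c(OC)c1 | intermediate
16 | methyl 3-(2-tert-butoxy-2-oxoethyl)-4-(TBSO)-5-methoxybenzoate | COC(=O)c1cc(CC(=O)OC(C)(C)C)c(O[Si](C)(C)C(C)(C)C)c(OC)c1 | intermediate
17 | [2-(TBSO)-3-methoxy-5-(methoxycarbonyl)phenyl]acetic acid | COC(=O)c1cc(CC(=O)O)c(O[Si](C)(C)C(C)(C)C)c(OC)c1 | intermediate
18 | mixed anhydride of 17 and pivalic acid | COC(=O)c1cc(CC(=O)OC(=O)C(C)(C)C)c(O[Si](C)(C)C(C)(C)C)c(OC)c1 | intermediate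
19 | methyl 3-[2-oxo-2-(Xc)ethyl]-4-(TBSO)-5-methoxybenzoate | COC(=O)c1cc(CC(=O)N2[C@@H](Cc3ccccc3)COC2=O)c(O[Si](C)(C)C(C)(C)C)c(OC)c1 | intermediate
20 | (Z)-dibutylboron enolate of 19 | COC(=O)c1cc(/C=C(\OB(CCCC)CCCC)N2[C@@H](Cc3ccccc3)COC2=O)c(O[Si](C)(C)C(C)(C)C)c(OC)c1 | intermediate
21 | dibutylboron aldolate of 22 | COc1cc([C@@H](OB(CCCC)CCCC)[C@@H](C(=O)N3[C@@H](Cc4ccccc4)COC3=O)c2cc(C(=O)OC)cc(OC)c2O[Si](C)(C)C(C)(C)C)ccc1O[Si](C)(C)C(C)(C)C | intermediate
22 | methyl 3-{(2S,3S)-3-hydroxy-1-oxo-1-(Xc)-3-[4-(TBSO)-3-methoxyphenyl]propan-2-yl}-4-(TBSO)-5-methoxybenzoate | COc1cc([C@@H](O)[C@@H](C(=O)N3[C@@H](Cc4ccccc4)COC3=O)c2cc(C(=O)OC)cc(OC)c2O[Si](C)(C)C(C)(C)C)ccc1O[Si](C)(C)C(C)(C)C | intermediate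
23 | methyl 3-{(1S,2R)-1,3-dihydroxy-1-[4-(TBSO)-3-methoxyphenyl]propan-2-yl}-4-(TBSO)-5-methoxybenzoate | COc1cc([C@@H](O)[C@@H](CO)c2cc(C(=O)OC)cc(OC)c2O[Si](C)(C)C(C)(C)C)ccc1O[Si](C)(C)C(C)(C)C | intermediate
24 | methyl 3-[(1S,2R)-1,3-dihydroxy-1-(4-hydroxy-3-methoxyphenyl)propan-2-yl]-4-hydroxy-5-methoxybenzoate | COc1cc([C@@H](O)[C@@H](CO)c2cc(C(=O)OC)cc(OC)c2O)ccc1O | intermediate
25 | methyl (2S,3R)-2-(4-hydroxy-3-methoxyphenyl)-3-(hydroxymethyl)-7-methoxy-2,3-dihydro-1-benzofuran-5-carboxylate | COC(=O)c1cc(OC)c2c(c1)[C@H](CO)[C@@H](c1ccc(O)c(OC)c1)O2 | intermediate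
26 | methyl (2S,3R)-3-(TBSOCH2)-2-[4-(TBSO)-3-methoxyphenyl]-7-methoxy-2,3-dihydro-1-benzofuran-5-carboxylate | COC(=O)c1cc(OC)c2c(c1)[C@H](CO[Si](C)(C)C(C)(C)C)[C@@H](c1ccc(O[Si](C)(C)C(C)(C)C)c(OC)c1)O2 | intermediate
27 | ArB–CH2OH | OCc1cc(OC)c2c(c1)[C@H](CO[Si](C)(C)C(C)(C)C)[C@@H](c1ccc(O[Si](C)(C)C(C)(C)C)c(OC)c1)O2 | intermediate
28 | ArB–CH2Br (fragment B) | BrCc1cc(OC)c2c(c1)[C@H](CO[Si](C)(C)C(C)(C)C)[C@@H](c1ccc(O[Si](C)(C)C(C)(C)C)c(OC)c1)O2 | intermediate
29 | 2,2'-[(2S)-3-ArA-propane-1,2-diyl]bis(4,4,5,5-tetramethyl-1,3,2-dioxaborolane) | COc1cc([C@@H](O[Si](C)(C)C(C)(C)C)[C@H](CO[Si](C)(C)C(C)(C)C)c2cc(C[C@H](CB3OC(C)(C)C(C)(C)O3)B3OC(C)(C)C(C)(C)O3)cc(OC)c2O[Si](C)(C)C(C)(C)C)ccc1O[Si](C)(C)C(C)(C)C | intermediate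
30 | 2,2'-[(2S)-2-(ArA-methyl)butane-1,4-diyl]bis(4,4,5,5-tetramethyl-1,3,2-dioxaborolane) | COc1cc([C@@H](O[Si](C)(C)C(C)(C)C)[C@H](CO[Si](C)(C)C(C)(C)C)c2cc(C[C@H](CCB3OC(C)(C)C(C)(C)O3)CB3OC(C)(C)C(C)(C)O3)cc(OC)c2O[Si](C)(C)C(C)(C)C)ccc1O[Si](C)(C)C(C)(C)C | intermediate
31 | (2R)-2-(ArA-methyl)butane-1,4-diol | COc1cc([C@@H](O[Si](C)(C)C(C)(C)C)[C@H](CO[Si](C)(C)C(C)(C)C)c2cc(C[C@H](CCO)CO)cc(OC)c2O[Si](C)(C)C(C)(C)C)ccc1O[Si](C)(C)C(C)(C)C | intermediate
32 | (4R)-4-(ArA-methyl)oxolan-2-ol (lactol, both anomers) | COc1cc([C@@H](O[Si](C)(C)C(C)(C)C)[C@H](CO[Si](C)(C)C(C)(C)C)c2cc(C[C@H]3COC(O)C3)cc(OC)c2O[Si](C)(C)C(C)(C)C)ccc1O[Si](C)(C)C(C)(C)C | intermediate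
33 | (4R)-4-(ArA-methyl)oxolan-2-one | COc1cc([C@@H](O[Si](C)(C)C(C)(C)C)[C@H](CO[Si](C)(C)C(C)(C)C)c2cc(C[C@H]3COC(=O)C3)cc(OC)c2O[Si](C)(C)C(C)(C)C)ccc1O[Si](C)(C)C(C)(C)C | intermediate
34 | lithium enolate of 33 | COc1cc([C@@H](O[Si](C)(C)C(C)(C)C)[C@H](CO[Si](C)(C)C(C)(C)C)c2cc(C[C@H]3COC(O[Li])=C3)cc(OC)c2O[Si](C)(C)C(C)(C)C)ccc1O[Si](C)(C)C(C)(C)C | intermediate
35 | (3R,4R)-4-(ArA-methyl)-3-(ArB-methyl)oxolan-2-one | COc1cc([C@@H](O[Si](C)(C)C(C)(C)C)[C@H](CO[Si](C)(C)C(C)(C)C)c2cc(C[C@H]3COC(=O)[C@@H]3Cc3cc(OC)c4c(c3)[C@H](CO[Si](C)(C)C(C)(C)C)[C@@H](c3ccc(O[Si](C)(C)C(C)(C)C)c(OC)c3)O4)cc(OC)c2O[Si](C)(C)C(C)(C)C)ccc1O[Si](C)(C)C(C)(C)C | intermediate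
36 | CNP0199264.2 | COc1cc([C@@H](O)[C@H](CO)c2cc(C[C@H]3COC(=O)[C@@H]3Cc3cc(OC)c4c(c3)[C@H](CO)[C@@H](c3ccc(O)c(OC)c3)O4)cc(OC)c2O)ccc1O | target

**Step count and risks**

Total step count: 22. Longest linear sequence: 12 steps (steps 1–8 and 19–22; the branch of steps 9–18, 21 and 22 is equally long).

Most likely to fail, first: step 6. The α-aryl imide enolises very easily, so the anti selectivity of the magnesium-catalysed aldol may erode and the acidic α-centre may epimerise under the amine base. The fallback changes the stereocontrol element to an open transition state with a Lewis-acid-bound aldehyde. It sets out from 5, which is coupled through 7 with 4-benzyl-1,3-oxazolidin-2-one (t-BuCOCl, Et3N, LiCl) to the imide F1, using the auxiliary enantiomer that leads to the (2R,3S) aldol. F1 is enolised with Bu2BOTf and i-Pr2NEt to its (Z)-dibutylboron enolate F2, which is added at −78 °C to 9 precomplexed with Et2AlCl. The open transition state should give the anti adduct F3 with the same (2R,3S) chain configuration as 11. LiBH4 reduction of F3 comes back to the route at 12.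

Second: step 19. One boron may take up no CH2 or two, giving chain-length mixtures, and facial control in the diboration may be weakened by the bulky silyl ethers. The fallback builds the same lactone by a carbene C–H insertion and sets out from 13. Hydroboration with 9-BBN gives the B-alkyl borane F4, which NaBO3 oxidises to the 3-arylpropan-1-ol F5. Esterification with glyoxylic acid chloride p-toluenesulfonylhydrazone (PhNMe2, then Et3N) gives the diazoacetate F6. Rh2(4R-MPPIM)4 in refluxing CH2Cl2 should then insert the carbene into the C–H bond β to the ester oxygen, closing the γ-lactone and setting the same stereocentre under catalyst control. This comes back to the route at 33.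

Third: step 20. The first oxidation may not discriminate enough between the two primary alcohols, so that the wrong hydroxymethyl group becomes the carbonyl. The fallback fixes the carbonyl carbon from the start and sets out from 13. Cross-metathesis with methyl acrylate (second-generation Grubbs catalyst) gives the (E)-enoate F7. Enantioselective conjugate borylation (CuCl, NaOt-Bu, Tol-BINAP, B2pin2, MeOH) gives the β-boryl ester F8. One Matteson homologation (BrCH2Cl, n-BuLi, −78 °C) gives the γ-boryl ester F9, and NaBO3 oxidation gives the γ-hydroxy ester F10, which lactonises on gentle warming. This comes back to the route at 33.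

**Further compounds**

F1 | step 6 | 3-{[5-allyl-2-(TBSO)-3-methoxyphenyl]acetyl}-4-benzyl-1,3-oxazolidin-2-one (one enantiomer; the auxiliary is drawn without its configuration in F1–F3) | C=CCc1cc(CC(=O)N2C(Cc3ccccc3)COC2=O)c(O[Si](C)(C)C(C)(C)C)c(OC)c1
F2 | step 6 | (Z)-dibutylboron enolate of F1 | C=CCc1cc(/C=C(\OB(CCCC)CCCC)N2C(Cc3ccccc3)COC2=O)c(O[Si](C)(C)C(C)(C)C)c(OC)c1
F3 | step 6 | 3-{(2R,3S)-2-[5-allyl-2-(TBSO)-3-methoxyphenyl]-3-hydroxy-3-[4-(TBSO)-3-methoxyphenyl]propanoyl}-4-benzyl-1,3-oxazolidin-2-one | COc1cc([C@@H](O)[C@H](C(=O)N3C(Cc4ccccc4)COC3=O)c2cc(CC=C)cc(OC)c2O[Si](C)(C)C(C)(C)C)ccc1O[Si](C)(C)C(C)(C)C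
F4 | step 19 | 9-(3-ArA-propyl)-9-borabicyclo[3.3.1]nonane | COc1cc([C@@H](O[Si](C)(C)C(C)(C)C)[C@H](CO[Si](C)(C)C(C)(C)C)c2cc(CCCB3C4CCCC3CCC4)cc(OC)c2O[Si](C)(C)C(C)(C)C)ccc1O[Si](C)(C)C(C)(C)C
F5 | step 19 | 3-ArA-propan-1-ol | COc1cc([C@@H](O[Si](C)(C)C(C)(C)C)[C@H](CO[Si](C)(C)C(C)(C)C)c2cc(CCCO)cc(OC)c2O[Si](C)(C)C(C)(C)C)ccc1O[Si](C)(C)C(C)(C)C
F6 | step 19 | 3-ArA-propyl diazoacetate | COc1cc([C@@H](O[Si](C)(C)C(C)(C)C)[C@H](CO[Si](C)(C)C(C)(C)C)c2cc(CCCOC(=O)C=[N+]=[N-])cc(OC)c2O[Si](C)(C)C(C)(C)C)ccc1O[Si](C)(C)C(C)(C)C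
F7 | step 20 | methyl (E)-4-ArA-but-2-enoate | COc1cc([C@@H](O[Si](C)(C)C(C)(C)C)[C@H](CO[Si](C)(C)C(C)(C)C)c2cc(C/C=C/C(=O)OC)cc(OC)c2O[Si](C)(C)C(C)(C)C)ccc1O[Si](C)(C)C(C)(C)C
F8 | step 20 | methyl (3R)-4-ArA-3-(4,4,5,5-tetramethyl-1,3,2-dioxaborolan-2-yl)butanoate | COc1cc([C@@H](O[Si](C)(C)C(C)(C)C)[C@H](CO[Si](C)(C)C(C)(C)C)c2cc(C[C@H](CC(=O)OC)B3OC(C)(C)C(C)(C)O3)cc(OC)c2O[Si](C)(C)C(C)(C)C)ccc1O[Si](C)(C)C(C)(C)C
F9 | step 20 | methyl (3R)-3-(ArA-methyl)-4-(4,4,5,5-tetramethyl-1,3,2-dioxaborolan-2-yl)butanoate | COc1cc([C@@H](O[Si](C)(C)C(C)(C)C)[C@H](CO[Si](C)(C)C(C)(C)C)c2cc(C[C@H](CC(=O)OC)CB3OC(C)(C)C(C)(C)O3)cc(OC)c2O[Si](C)(C)C(C)(C)C)ccc1O[Si](C)(C)C(C)(C)C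
F10 | step 20 | methyl (3R)-3-(ArA-methyl)-4-hydroxybutanoate | COc1cc([C@@H](O[Si](C)(C)C(C)(C)C)[C@H](CO[Si](C)(C)C(C)(C)C)c2cc(C[C@H](CC(=O)OC)CO)cc(OC)c2O[Si](C)(C)C(C)(C)C)ccc1O[Si](C)(C)C(C)(C)C
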